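A direct plan would acylate 2-methoxyresorcinol to the acetophenone A1, benzylate its 4-OH to give A2 and condense A2 with 4-methoxybenzaldehyde to the chalcone A3.
It would then rearrange A3 with Tl(NO3)3 (trivalent thallium) to the benzyl-protected isoflavone A4, hydrogenolyse A4 to the 7-hydroxyisoflavone A5 and prenylate the 7-OH of A5 last.
The weakest steps would be the benzyl protection and its hydrogenolysis: two steps without gain in complexity, needed only because the prenyl alkene would survive neither the oxidant nor H2 over Pd/C.
The hydrogenolysis would also have to spare the C2=C3 bond of the pyranone on late material.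
Equally weak would be the oxidative 1,2-aryl shift: it would need a full equivalent of a toxic thallium salt on the most advanced intermediate, and the closure of ring C would hang on a rearrangement that competes with aurone and flavone formation.

**Plan of the new route**
The retrosynthesis cuts O1–C2 and C2–C3 of ring C (a one-carbon unit), then the O7–prenyl bond, then ring A itself at C4a–C5.
The last cut is possible because ring A with its three contiguous oxygens (C4a, C8a–O1, C8–OMe, C7–O, C6, C5) is the skeleton of maltol (2-CH3, C2–O1, C3–O, C4=O, C5, C6), an isomer of pyrogallol.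
The 2-methyl group of O-methylmaltol is acylated with the arylacetyl unit that carries ring B; base then opens the γ-pyranone and refolds the masked tetracarbonyl chain into the acylresorcinol, an isomerisation.
The rings arise in the order B (bought), A (from the pyranone, key step), C (last, after O-prenylation of the phenol that the key step sets free).
No protecting group, oxidant, hydrogenation or aryl shift occurs, and the prenyl ether meets only K2CO3 and an amide acetal below 70 °C.
Key step: step 4

Remark: the double-bond geometries written for 6 and 9 are the expected ones; both double bonds are consumed in the same flask, so the geometry has no consequence.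

Step 1
Reactants: 1 maltol (3-hydroxy-2-methyl-4H-pyran-4-one)
Product: 2 3-methoxy-2-methyl-4H-pyran-4-one
Conditions: MeI (1.5 equiv), K2CO3 (1.5 equiv), acetone, reflux
Reagents that add atoms: iodomethane, CI
Why: Williamson O-methylation of the acidic enolic 3-OH, the only nucleophilic site of maltol, installs the future 8-OMe and removes the acidic proton before the carbanion chemistry.

Step 2
Reactants: 3 2-(4-methoxyphenyl)acetyl chloride
Product: 4 N-methoxy-2-(4-methoxyphenyl)-N-methylacetamide
Conditions: MeNHOMe·HCl (1.1 equiv), Et3N (2.2 equiv), CH2Cl2, 0 °C to rt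
Reagents that add atoms: N,O-dimethylhydroxylamine hydrochloride, CNOC.Cl
Why: N-acylation of the hydroxylamine gives the Weinreb amide, chosen because its benzylic protons are less acidic than those of an ester and its tetrahedral adduct does not collapse before work-up.

Step 3
Reactants: 2 3-methoxy-2-methyl-4H-pyran-4-one, 4 N-methoxy-2-(4-methoxyphenyl)-N-methylacetamide
Product: 5 3-methoxy-2-[3-(4-methoxyphenyl)-2-oxopropyl]-4H-pyran-4-one
Conditions: LiN(SiMe3)2 (1.1 equiv), THF, −78 °C; then 4, −78 to 0 °C; aq. NH4Cl
Reagents that add atoms: none
Why: Lateral (vinylogous) deprotonation of the 2-methyl group of the γ-pyranone gives a dienolate that reacts at the exocyclic carbon, and its Claisen-type acylation by the Weinreb amide stops at the chelated tetrahedral adduct, so the acidic product is not exposed to the base.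

Step 4
Reactants: 5 3-methoxy-2-[3-(4-methoxyphenyl)-2-oxopropyl]-4H-pyran-4-one
Product: 7 1-(2,4-dihydroxy-3-methoxyphenyl)-2-(4-methoxyphenyl)ethan-1-one, via β-methoxyenone trione 6 (not isolated)
Conditions: NaOMe (3 equiv), MeOH, 60 °C, Ar; then 1 M HCl, 0 °C
Reagents that add atoms: none
Why: Methoxide should add to the unsubstituted C6 of the pyranone (C5 of the target) and the O1–C6 bond should open by E1cB to the β-methoxyenone 6, a masked 1,3,5,7-tetracarbonyl chain in which the former ring oxygen has become the C8a enolate oxygen. The doubly activated methylene C4a then attacks C5 in an intramolecular addition–elimination (vinylogous Claisen condensation, 6-endo-trig, closing ring A as C4a–C8a–C8–C7–C6–C5), methoxide leaves and two enolisations give the resorcinol bis-phenoxide, so that 5 and 7 are isomers. The closest known reaction type is the base-induced conversion of 2-(2-oxoalkyl)-4-pyranones and the derived polyketones into acylresorcinols in biomimetic polyketide aromatisations. No stereocentre survives, since the methoxy-bearing carbon of 6 becomes the planar C8 of the arene. The selectivity needed is the mode of folding: C4a is the only carbon between two carbonyl groups that can reach an electrophile through a six-membered transition state, C5 stays a non-enolisable electrophile as long as it is an enol ether (so C6 cannot act as a carbanion toward the C4 ketone), the aldol of the benzylic C3 onto the C7 ketone needs a less acidic site, and reclosure through oxygen only returns 5, whereas aromatisation is irreversible.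

Step 5
Reactants: 7 1-(2,4-dihydroxy-3-methoxyphenyl)-2-(4-methoxyphenyl)ethan-1-one
Product: 8 1-{2-hydroxy-3-methoxy-4-[(3-methylbut-2-en-1-yl)oxy]phenyl}-2-(4-methoxyphenyl)ethan-1-one
Conditions: prenyl bromide (1.05 equiv), K2CO3 (1.1 equiv), acetone, 50 °C
Reagents that add atoms: 1-bromo-3-methylbut-2-ene (prenyl bromide), CC(C)=CCBr
Why: Williamson etherification should select the 4-OH (the future 7-O), which is para to the ketone and the more acidic, while the 2-OH is held in a hydrogen bond to the carbonyl; one equivalent of halide and a weak base at 50 °C avoid bis-alkylation, C-alkylation and Claisen rearrangement.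

Step 6
Reactants: 8 1-{2-hydroxy-3-methoxy-4-[(3-methylbut-2-en-1-yl)oxy]phenyl}-2-(4-methoxyphenyl)ethan-1-one
Product: 10 8-methoxy-3-(4-methoxyphenyl)-7-[(3-methylbut-2-en-1-yl)oxy]-4H-chromen-4-one, via enaminone 9 (not isolated)
Conditions: Me2NCH(OMe)2 (2.5 equiv), THF, 65 °C
Reagents that add atoms: N,N-dimethylformamide dimethyl acetal, COC(OC)N(C)C
Why: Aminomethylenation of the activated benzylic methylene by the amide acetal gives enaminone 9, whose aminomethylene carbon is attacked by the ortho phenol (6-endo-trig addition, then loss of dimethylamine) to close ring C under neutral conditions that leave the prenyl ether untouched.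

**Compound list**
1 | maltol (3-hydroxy-2-methyl-4H-pyran-4-one) | Cc1occc(=O)c1O | starting material
2 | 3-methoxy-2-methyl-4H-pyran-4-one | COc1c(C)occc1=O | intermediate
3 | 2-(4-methoxyphenyl)acetyl chloride | COc1ccc(CC(Cl)=O)cc1 | starting material
4 | N-methoxy-2-(4-methoxyphenyl)-N-methylacetamide | COc1ccc(CC(=O)N(C)OC)cc1 | intermediate
5 | 3-methoxy-2-[3-(4-methoxyphenyl)-2-oxopropyl]-4H-pyran-4-one | COc1ccc(CC(=O)Cc2occc(=O)c2OC)cc1 | intermediate
6 | (7E)-5,8-dimethoxy-1-(4-methoxyphenyl)oct-7-ene-2,4,6-trione (racemic, drawn as the triketo tautomer) | COc1ccc(CC(=O)CC(=O)C(OC)C(=O)/C=C/OC)cc1 | intermediate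
7 | 1-(2,4-dihydroxy-3-methoxyphenyl)-2-(4-methoxyphenyl)ethan-1-one | COc1ccc(CC(=O)c2ccc(O)c(OC)c2O)cc1 | intermediate
8 | 1-{2-hydroxy-3-methoxy-4-[(3-methylbut-2-en-1-yl)oxy]phenyl}-2-(4-methoxyphenyl)ethan-1-one | COc1ccc(CC(=O)c2ccc(OCC=C(C)C)c(OC)c2O)cc1 | intermediate
9 | (E)-3-(dimethylamino)-1-{2-hydroxy-3-methoxy-4-[(3-methylbut-2-en-1-yl)oxy]phenyl}-2-(4-methoxyphenyl)prop-2-en-1-one | CN(C)/C=C(\c1ccc(OC)cc1)C(=O)c1ccc(OCC=C(C)C)c(OC)c1O | intermediate
10 | 8-methoxy-3-(4-methoxyphenyl)-7-[(3-methylbut-2-en-1-yl)oxy]-4H-chromen-4-one (achiral) | COc1ccc(-c2coc3c(OC)c(OCC=C(C)C)ccc3c2=O)cc1 | target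

**Count and risks**
Total step count: 6. Longest linear sequence: 5 steps (steps 1, 3, 4, 5 and 6); step 2 is a one-step branch.

Steps most likely to fail:

Step 4. The enolate of 5 may resist attack by methoxide, so that the ring does not open. The opened chain may also fold by aldol attack of the benzylic carbon on the C7 ketone, or methoxide may cleave the arylacetyl group by retro-Claisen reaction. The fallback sets out from 3 and comes back at 7, and gives up the pyranone as source of ring A. 2-Methoxybenzene-1,3-diol F1 would be C-acylated with 3 in BF3·OEt2 at 85 °C (Friedel–Crafts acylation; C4 and C6 of the symmetric diol are equivalent, and the boron chelate of the product should prevent a second acylation). Aqueous hydrolysis should then give 7, after which steps 5 and 6 follow unchanged.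

Step 3. Proton transfer from the benzylic CH2 of 4 to the pyranone carbanion, or conjugate self-addition of the carbanion to a second pyranone, may consume the nucleophile. The fallback sets out from 2 and comes back at 5 without a basic carbanion. Soft enolisation of 2 with Me3SiOSO2CF3 and Et3N in CH2Cl2 at 0 °C should give 3-methoxy-2-methylidene-4-[(trimethylsilyl)oxy]-2H-pyran F2, the anhydrobase of the 4-silyloxypyrylium ion. F2 would then be acylated at its exocyclic carbon by acid chloride 3 with ZnCl2 (0.1 equiv) in CH2Cl2 at −20 °C (Mukaiyama-type acylation), returning to 5.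

Step 5. Alkylation of both phenols or C-prenylation may compete with the wanted mono-etherification. The fallback sets out from 7 and comes back at 8 by a Mitsunobu etherification with 3-methylbut-2-en-1-ol, PPh3 and diisopropyl azodicarboxylate in THF at 0 °C. Only the more acidic, non-chelated 4-OH should protonate the betaine, and no new compound is made on the way.

Further compounds
F1 | step 4 | 2-methoxybenzene-1,3-diol | COc1c(O)cccc1O
F2 | step 3 | 3-methoxy-2-methylidene-4-[(trimethylsilyl)oxy]-2H-pyran | C=C1OC=CC(O[Si](C)(C)C)=C1OC
F0 | step 5 | none | none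
A1 | direct plan | 1-(2,4-dihydroxy-3-methoxyphenyl)ethan-1-one | CC(=O)c1ccc(O)c(OC)c1O
A2 | direct plan | 1-[4-(benzyloxy)-2-hydroxy-3-methoxyphenyl]ethan-1-one | CC(=O)c1ccc(OCc2ccccc2)c(OC)c1O
A3 | direct plan | (E)-1-[4-(benzyloxy)-2-hydroxy-3-methoxyphenyl]-3-(4-methoxyphenyl)prop-2-en-1-one | COc1ccc(/C=C/C(=O)c2ccc(OCc3ccccc3)c(OC)c2O)cc1
A4 | direct plan | 7-(benzyloxy)-8-methoxy-3-(4-methoxyphenyl)-4H-chromen-4-one | COc1ccc(-c2coc3c(OC)c(OCc4ccccc4)ccc3c2=O)cc1
A5 | direct plan | 7-hydroxy-8-methoxy-3-(4-methoxyphenyl)-4H-chromen-4-one | COc1ccc(-c2coc3c(OC)c(O)ccc3c2=O)cc1
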